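The ochre run had lost 77.0% of its starting material at 10.0 min and held 62% as target, so 80.5% of what was lost had arrived as target. By 20.0 min starting material had fallen a further 15 percentage points, but target had risen 7 points. Their ratio, 46.7%, is the marginal yield: target gained per starting material lost in the same interval, also called the differential yield. It is a reading, and each of those differences carries 2.1 points of scatter, yet the late value is lower than the early one.

the same everywhere: starting material 0.25 M
- ochre: partner 0.75 M; second substrate 0.25 M; third substrate 0.125 M; run made earlier
- green: partner 0.75 M; second substrate 0.12 M; third substrate 0.125 M; run made earlier
- red: partner 0.75 M; second substrate 0.19 M; third substrate 0.125 M; run made earlier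
- blue: partner 1.1 M; second substrate 0.25 M; third substrate 0.125 M; run made earlier
- Wednesday's: partner 0.750 M; second substrate 0.250 M; third substrate 0.125 M (fed, over 1.60 h); all but third substrate at the start; third substrate goes in evenly over 1.60 h, the run ends at 2.0 h; time 2.0 h
- Friday's: partner 0.750 M; second substrate 0.250 M; third substrate 0.125 M; a single well-mixed tank run continuously and read at steady state, 2.0 h in it on average
- Sunday's: partner 0.750 M; second substrate 0.250 M; third substrate 0.125 M; a single well-mixed tank run continuously and read at steady state, 6.00 h in it on average
- Saturday's: partner 0.750 M; second substrate 0.250 M; third substrate 0.125 M; everything together in a closed stirred flask, run for 2.0 h; time 2.0 h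

- ochre (time / min: target / %, starting material / %): 10.0: 62, 23; 20.0: 69, 8; 30.0: 69, 4; 60.0: 67, 1; 120: 72, 0
- green (time / min: target / %, starting material / %): 15.0: 69, 11; 30.0: 72, 3; 40.0: 74, 1; 60.0: 75, 4; 80.0: 73, 2
- red (time / min: target / %, starting material / %): 6.00: 51, 32; 20.0: 69, 9; 30.0: 71, 2; 50.0: 73, 1; 80.0: 71, 0
- blue (time / min: target / %, starting material / %): 6.00: 68, 21; 10.0: 75, 10; 20.0: 80, 3; 40.0: 83, 1; 80.0: 81, 0

(scatter of a reading: 1.5 percentage points)

- the stated concentrations are those of everything mixed, before any reaction; amounts are the same in each set-up
- what was read earlier has a scatter of 1.5 percentage points, one standard deviation
- the feed brings no volume worth counting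
- the earlier runs were made in a closed, stirred flask

1. the set-up with the highest amount of target at the outlet or at the end, in percent of the starting material put in ("none" if the first two lie within 2 percentage points) (Wednesday's / Friday's / Sunday's / Saturday's / none)
2. amount of target at the outlet or at the end, in percent of the starting material put in, Wednesday's
3. amount of target at the outlet or at the end, in percent of the starting material put in, Friday's
4. amount of target at the outlet or at the end, in percent of the starting material put in, Sunday's
5. amount of target at the outlet or at the end, in percent of the starting material put in, Saturday's

Ochre, a closed flask, passes through both values, and their mixture is what its plateau shows, so Saturday's, with the same charge, is reckoned here near 69%. A steady tank does not pass through them. It holds one composition, and what leaves it is the converted fraction times the marginal yield at the outlet. Both mean stays are longer than the 20.0 min ochre took to reach 8% starting material, so Friday's and Sunday's are reckoned here near 46.7%, with little difference between them. Wednesday's holds third substrate back, and no earlier run varied third substrate, so what this does is a supposition here: if third substrate draws on partner, the feed leaves more partner beside the starting material early in Wednesday's, and blue, richer in partner, read higher than ochre. On that supposition Wednesday's is put above Saturday's.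

The forecast gives 76% for Wednesday's, 62% for Friday's, 65% for Sunday's and 70% for Saturday's, and names Wednesday's. Its ground for the tanks is: “A tank sits at depleted partner”. On the tanks it parts from the reckoning here, standing higher than 46.7%.

The flasks give 74.3% for Wednesday's, 47.9% for Friday's, 47.0% for Sunday's and 69.1% for Saturday's; the best is Wednesday's.

    third substrate + partner → third product (k = 0.00890 /M/s)
    starting material + target → side product (k = 0.00300 /M/s)
    starting material + partner → target (k = 0.00490 /M/s)
    second substrate + partner → second product (k = 0.00530 /M/s)

Friday's returned 52.3% of the starting material it lost and Sunday's 48.6%, beside the marginal yield of 46.7% read from ochre. In Sunday's tank, starting material enters a mixture already holding target. Without the reaction of starting material with target, Sunday's rises from 47.0% to 94.3%, which is 89% of what is missing. Side product, each unit counted as two, stands at 49.7% at Sunday's outlet.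

The earlier runs and the new flask come from a simulation for an exercise; the scatter is artificial.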